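Count what gamma's feed delivers while partner still lives.

| flask | substrate | partner | protic impurity | remark | time |
|---|---|---|---|---|---|
| north-west | 0.38 M | 0.50 equiv | 0.19 M | run made earlier |  |
| west | 0.38 M | 0.25 equiv | 0.19 M | run made earlier |  |
| north-east | 0.38 M | 1 equiv | 0.19 M | run made earlier |  |
| south | 0.76 M | 0.50 equiv | 0.19 M | run made earlier |  |
| gamma | 0.38 M (fed, over 15 h) | 0.500 equiv | 0.190 M | all else is in the flask from the start; the feed brings no volume worth counting | 25 h |
| beta | 0.38 M | 0.500 equiv (fed, over 15 h) | 0.190 M | all else is in the flask from the start; the feed brings no volume worth counting | 25 h |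
| eta | 0.38 M | 0.500 equiv | 0.190 M | everything together at the start | 25 h |

| run | time / h | side product / % | target / % | substrate / % |
|---|---|---|---|---|
| north-west | 6.00 | 30.8 | 7.7 | 46.5 |
| north-west | 12.0 | 34.8 | 2.6 | 41.6 |
| north-west | 20.0 | 37.5 | 0.9 | 41.9 |
| north-west | 25.0 | 36.3 | 0.3 | 42.0 |
| west | 1.33 | 6.0 | 12.2 | 77.7 |
| west | 3.00 | 12.0 | 9.2 | 73.8 |
| west | 6.00 | 19.8 | 2.5 | 68.8 |
| west | 15.0 | 21.0 | 0.3 | 68.4 |
| north-east | 4.00 | 23.9 | 36.1 | 14.6 |
| north-east | 8.00 | 31.1 | 20.8 | 8.8 |
| north-east | 12.0 | 31.4 | 10.2 | 8.3 |
| north-east | 15.0 | 34.5 | 4.9 | 9.5 |
| south | 2.00 | 25.9 | 21.9 | 42.3 |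
| south | 5.00 | 42.1 | 9.3 | 33.6 |
| south | 10.0 | 50.5 | 3.0 | 29.8 |
| south | 15.0 | 50.5 | 0 | 29.8 |

(each reading ± 1 percentage point)

* the flask that comes out highest in amount of side product, in percent of the substrate charged; "all alike" if 1.5 percentage points covers them all (gamma / beta / eta / all alike)
* amount of side product at the end, in percent of the substrate charged, gamma
* amount of side product at the end, in percent of the substrate charged, beta
* amount of side product at the end, in percent of the substrate charged, eta

- percentages count the substrate that a species holds: one side product counts as two
- the numbers in the tables scatter with a standard deviation of 1 percentage point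

Which flask needs reckoning? Eta repeats the north-west recipe, which read 36.3% at 25.0 h; gamma resembles no earlier run.

How much target did west make? Each side product holds two substrates, one of which came as target, so target made is substrate gone less 0.5 of the side product: 21.1% at the end. Against 0.25 equiv of partner, 84.4% of partner made target, and the rest died otherwise.

How fast does partner die? West had made 19.3% by 1.33 h, so partner fell at 1.85 h⁻¹, and the otherwise-share of that is 0.289 h⁻¹, pseudo-first-order in partner.

Isn't that weak? Yes: it hangs on a gap of 1.8 points with a scatter of 1 point, so it is a rough reading.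

What does gamma do with it? Partner is the limiting reagent; in my reckoning gamma's partner drains by the fed substrate and by this loss together, and it reaches zero at 3.99 h. That gives the partner budget, the share of the substrate charge fed to gamma by that reckoned time: 26.6%. It takes fed substrate as reacting at once, so it errs high.

And the side product? In north-west, the final readings give target coupled over target lost unseen, and that ratio divided by the final c_substrate reads 5.31 M⁻¹. Taking c_substrate as 0.101 M while gamma's target lives, 35.0% of target couples, so I say 18.6%. Beta I put slightly above eta, unsized.

The forecast names beta highest, with gamma 7% (3% to 13%), lower than mine, beta 39% (34% to 44%) and eta 37% (35% to 39%), holding for gamma “target mostly quenched by impurity before substrate accumulates”.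

The flasks give gamma 13.2%, beta 38.5% and eta 36.9%, with beta highest.

    target → over-reaction product (k = 4.08 × 10⁻⁵ s⁻¹)
    substrate + target → side product (k = 1.75 × 10⁻⁴ M⁻¹ s⁻¹)
    substrate + partner → target + by-product (k = 0.00124 M⁻¹ s⁻¹)
    partner + protic impurity → quenched reagent (k = 5.27 × 10⁻⁴ M⁻¹ s⁻¹)

Gamma made 0.0749 M of by-product, one per target, which is less than the budget of 0.101 M, so the budget ran high there. In beta the largest single effect on side product is the loss of target to over-reaction product: taking that step away lifts the amount from 38.5% to 62.1%. For a neighbouring flask, gamma with 0.048 M of protic impurity, scaling the partner loss gives 0.0729 h⁻¹, which budgets 0.152 M; that flask made 0.151 M of by-product and 23.0% of side product.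

The readings come from a simulation for substances that don't exist.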